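Everything rests on disconnecting ring B at C9–C10. C10 is a quaternary ring-fusion carbon that carries a methyl group (C20) and is bonded to C9, so it can be reached as a tertiary radical: an iron hydride adds a hydrogen atom to C20 of a ring-A 10(20)-methylene, and the C10 radical attacks C9 of an enoate held on the C5 side chain. One operation thus makes ring B, the C9–C10 bond, the C20 methyl and the C9/C10 stereocentres of a trans-decalin. The precursor is a cyclohexane (ring A) with the C10 methylene, C4 bearing methyl and CH2SiMe2Ph (latent C18–OH), and an equatorial C5 chain: C6–OTBS, C8 dioxolane, (E)-C9=C11–CO2Me.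

Key step: step 9

Assumption: in step 5 the enantiomer of the chiral imidazolinium ligand is the one that places the silylmethyl group on the enone face giving the (R)-quaternary carbon.

Design remarks
- Labdane numbering is used throughout: C18 = 4α-CH2O, C19 = 4β-CH3, C20 = 10β-CH3, C17 = methylene on C8. The target is (4R,5R,6S,9S,10R,13Z), with the 6-OH equatorial (α).
- C18 is carried as CH2SiMe2Ph until ring B is closed. The silylmethyl arm is the larger C4 substituent when C5 is functionalised, and its oxidation needs an electrophile and a peracid, which the C10 methylene would not survive.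
- The enoate arrives with the aldehyde fragment. No olefin metathesis is run on a compound holding both the C10 methylene and a vinyl group, where ring closure to a cyclohexene would compete.
- The C5–C6 bond is made by an open-transition-state allylsilane addition. This gives the syn (5R,6S) pair and delivers the C10 methylene in the same step; a closed aldol of the cyclic enolate would favour the C6 epimer.
- C8 is methylenated with a non-basic reagent before the side chain is attached.
- The C15 acid is masked as a fluoride-labile ester, because saponification would also cleave the benzoate.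

Step 1
Reactants: 1 diethyl oxalate
Product: 2 ethyl 2-oxopent-4-enoate
Conditions: allylMgBr (1.0 equiv) added to 1 (1.5 equiv), THF/Et2O, −78 °C; AcOH, −78 °C
Reagents that add atoms: allylmagnesium bromide, C=CC[Mg]Br
Why: Acyl substitution of one oxalate ester by the Grignard reagent should stop at the ketone, because the chelated tetrahedral magnesium alkoxide persists at −78 °C until the acidic quench (α-keto ester synthesis from an oxalate); no stereocentre is formed.

Step 2
Reactants: 2 ethyl 2-oxopent-4-enoate
Product: 3 ethyl 2-(prop-2-en-1-yl)-1,3-dioxolane-2-carboxylate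
Conditions: Me3SiOCH2CH2OSiMe3, TMSOTf (5 mol%), CH2Cl2, −78 → 0 °C
Reagents that add atoms: 1,2-bis(trimethylsilyloxy)ethane, C[Si](C)(C)OCCO[Si](C)(C)C
Why: Silyl-triflate-catalysed acetalisation with the bis-silylated diol should convert the electrophilic keto group into the dioxolane under aprotic, cold conditions that leave the β,γ-double bond out of conjugation.

Step 3
Reactants: 3 ethyl 2-(prop-2-en-1-yl)-1,3-dioxolane-2-carboxylate
Product: 5 methyl (2E)-3-[2-(prop-2-en-1-yl)-1,3-dioxolan-2-yl]prop-2-enoate, via 2-(prop-2-en-1-yl)-1,3-dioxolane-2-carbaldehyde 4 (not isolated)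
Conditions: i-Bu2AlH (1.1 equiv), CH2Cl2, −78 °C; then Ph3P=CHCO2Me, −78 °C → rt
Reagents that add atoms: methyl (triphenylphosphoranylidene)acetate, COC(=O)C=P(c1ccccc1)(c1ccccc1)c1ccccc1
Why: Partial reduction of the α,α-dialkoxy ester should stop at the aluminium hemiacetal, and the aldehyde released on warming is trapped in the same flask by the stabilised ylide in an (E)-selective Wittig reaction.

Step 4
Reactants: 5 methyl (2E)-3-[2-(prop-2-en-1-yl)-1,3-dioxolan-2-yl]prop-2-enoate
Product: 7 methyl (2E)-3-[2-(2-oxoethyl)-1,3-dioxolan-2-yl]prop-2-enoate, via secondary ozonide 6 (not isolated)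
Conditions: O3, CH2Cl2, −78 °C (Sudan Red 7B as end-point indicator); then Me2S, −78 °C → rt
Reagents that add atoms: ozone, [O-][O+]=O
Why: Ozonolysis with reductive work-up should cleave the electron-rich terminal alkene well before the electron-poor γ,γ-dialkoxy enoate reacts, unveiling the C6 aldehyde.

Step 5
Reactants: 8 3-methylcyclohex-2-en-1-one; 9 (chloromethyl)dimethyl(phenyl)silane
Product: 12 (3R)-3-{[dimethyl(phenyl)silyl]methyl}-3-methylcyclohex-1-en-1-yl trifluoromethanesulfonate, via silylmethyl Grignard reagent 10 (not isolated), via chloromagnesium enolate 11 (not isolated)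
Conditions: 9, Mg, Et2O, reflux; then Cu(OTf)2 (3 mol%), chiral imidazolinium chloride (NHC precursor, 4 mol%), 8 added slowly, Et2O, 0 °C; then PhNTf2, THF, 0 °C → rt
Reagents that add atoms: N-phenylbis(trifluoromethanesulfonimide), O=S(=O)(N(c1ccccc1)S(=O)(=O)C(F)(F)F)C(F)(F)F
Why: Copper-catalysed asymmetric conjugate addition of the Grignard reagent, steered by the chiral N-heterocyclic carbene on copper, should add the silylmethyl group to one enone face and set the quaternary C4 as R; O-sulfonylation of the regiodefined C10=C5 magnesium enolate in the same flask stores that regiochemistry as the enol triflate.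

Step 6
Reactants: 12 (3R)-3-{[dimethyl(phenyl)silyl]methyl}-3-methylcyclohex-1-en-1-yl trifluoromethanesulfonate
Product: 13 dimethyl{[(1R)-1-methyl-3-[(trimethylsilyl)methyl]cyclohex-2-en-1-yl]methyl}(phenyl)silane
Conditions: Me3SiCH2MgCl (1.5 equiv), Pd(PPh3)4 (5 mol%), Et2O/THF, 0 °C → rt
Reagents that add atoms: (trimethylsilyl)methylmagnesium chloride, C[Si](C)(C)C[Mg]Cl
Why: Palladium-catalysed Kumada coupling of the enol triflate with the silylmethyl Grignard reagent should give the allylsilane with the double bond fixed at C10=C5 and C20 attached; C4 is untouched.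

Step 7
Reactants: 13 dimethyl{[(1R)-1-methyl-3-[(trimethylsilyl)methyl]cyclohex-2-en-1-yl]methyl}(phenyl)silane; 7 methyl (2E)-3-[2-(2-oxoethyl)-1,3-dioxolan-2-yl]prop-2-enoate
Product: 14 methyl (2E)-3-{2-[(2S)-2-[(1R,2R)-2-{[dimethyl(phenyl)silyl]methyl}-2-methyl-6-methylidenecyclohexyl]-2-hydroxyethyl]-1,3-dioxolan-2-yl}prop-2-enoate
Conditions: BF3·OEt2 (1.2 equiv), CH2Cl2, −78 °C; aq. NaHCO3
Reagents that add atoms: none
Why: In this Hosomi–Sakurai allylation C5 of the allylsilane attacks the BF3-activated aldehyde through an open antiperiplanar transition state (anti SE2′) while the double bond moves to C10=C20; the aldehyde is expected to enter C5 opposite the pseudoaxial silylmethyl arm of C4 (C6 trans to C18) and, as with an (E)-crotylsilane, with its chain turned away from C4, which gives the syn C5/C6 pair (5R,6S).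

Step 8
Reactants: 14 (the homoallylic alcohol from step 7)
Product: 15 methyl (2E)-3-{2-[(2S)-2-[(tert-butyldimethylsilyl)oxy]-2-[(1R,2R)-2-{[dimethyl(phenyl)silyl]methyl}-2-methyl-6-methylidenecyclohexyl]ethyl]-1,3-dioxolan-2-yl}prop-2-enoate
Conditions: TBSOTf, 2,6-lutidine, CH2Cl2, −78 → 0 °C
Reagents that add atoms: tert-butyldimethylsilyl trifluoromethanesulfonate, CC(C)(C)[Si](C)(C)OS(=O)(=O)C(F)(F)F
Why: Silylation of the hindered secondary alcohol with the silyl triflate and a non-nucleophilic base; no stereocentre is affected.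

Step 9
Reactants: 15 (the 10(20)-methylene ring-A enoate from step 8)
Product: 16 methyl (4R,5R,6S,9R,10S)-6-[(tert-butyldimethylsilyl)oxy]-18-[dimethyl(phenyl)silyl]-8,8-(ethylenedioxy)-13,14,15,16,17-pentanorlabdan-12-oate
Conditions: Fe(acac)3 (1.0 equiv), PhSiH3 (3 equiv), EtOH/HOCH2CH2OH (5:1), degassed, 0.02 M, 60 °C
Reagents that add atoms: none
Why: Fe(acac)3 and the ethanolysed silane should generate an iron hydride (trivalent iron) that donates H• to the terminal carbon C20 of the methylene, so that the unpaired electron sits on C10, now tertiary and carrying the C20 methyl; this nucleophilic radical adds to C9, the β-carbon of the enoate, and the resulting C11 radical is reduced by divalent iron and protonated by ethanol. The closest known reaction type is the iron-hydride hydrogen-atom-transfer-initiated Giese (reductive olefin) coupling in its intramolecular form, which is established for quaternary carbons and trans-decalins. Ring B forms in the 6-exo-trig mode (C10 to C9, with C9=C11 outside the new ring), preferred over 7-endo by ring size and polarity matching and helped by the gem-dialkoxy carbon C8 in the tether. C10 is controlled by C5: in a chair-like transition state with the C5 chain and the C6 silyl ether equatorial, C9 reaches the α-lobe of the radical, away from the axial C19 methyl on C4, so that C20 ends axial and trans to H-5. C9 is controlled by the same chair, in which the ester-bearing terminus C11 lies equatorial (9α-H); this centre later sits next to the C8 ketone and can converge on the same equatorial epimer. The step needs chemoselective hydrogen-atom transfer to the methylene and trans ring fusion; the first follows from the donor and acceptor character of the two alkenes, the second from the equatorial anchor at C5 and the 1,3-diaxial shielding by C19.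

Step 10
Reactants: 16 (the trans-decalin ketal ester from step 9)
Product: 17 methyl (4R,5R,6S,9R,10S)-6-[(tert-butyldimethylsilyl)oxy]-8,8-(ethylenedioxy)-18-hydroxy-13,14,15,16,17-pentanorlabdan-12-oate
Conditions: KBr, NaOAc, AcOOH (32% in AcOH), AcOH, rt
Reagents that add atoms: peracetic acid, CC(=O)OO
Why: In this Fleming–Tamao oxidation electrophilic bromodesilylation removes the phenyl group from silicon and the peracid then inserts oxygen into the C18–Si bond; it is placed here because the molecule no longer has an alkene, and the dioxolane keeps C8 safe from Baeyer–Villiger oxidation.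

Step 11
Reactants: 17 (the 18-hydroxy ketal ester from step 10)
Product: 18 methyl (4R,5R,6S,9R,10S)-6-[(tert-butyldimethylsilyl)oxy]-18-hydroxy-8-oxo-13,14,15,16,17-pentanorlabdan-12-oate
Conditions: PPTS (0.3 equiv), acetone/H2O (9:1), 55 °C
Reagents that add atoms: water, O
Why: Mild acid-catalysed acetal hydrolysis should release the C8 ketone from the dioxolane, which is strained by its syn-axial contact with C20, without cleaving the silyl ether; C9, now α to the ketone, can settle into its more stable equatorial (9α-H) configuration.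

Step 12
Reactants: 18 (the 8-oxo ester from step 11)
Product: 19 methyl (4R,5R,6S,9S,10R)-6-[(tert-butyldimethylsilyl)oxy]-18-hydroxy-13,14,15,16-tetranorlabd-8(17)-en-12-oate
Conditions: Zn, CH2Br2, TiCl4, THF (reagent pre-formed at 0 °C, excess); then 18, CH2Cl2, rt
Reagents that add atoms: dibromomethane, BrCBr
Why: Takai–Lombardo methylenation with the non-basic zinc/titanium methylene reagent should convert the hindered, enolisable ketone into the 8(17)-alkene without β-elimination of the C6 silyloxy group, epimerisation at C9 or attack on the ester; the free alcohol only consumes reagent.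

Step 13
Reactants: 19 (the 8(17)-ene ester from step 12)
Product: 20 (4R,5R,6S,9S,10R)-6-[(tert-butyldimethylsilyl)oxy]-13,14,15,16-tetranorlabd-8(17)-ene-12,18-diol
Conditions: LiAlH4, THF, 0 °C
Reagents that add atoms: none
Why: Hydride reduction of the ester to the primary C12 alcohol; the alkene and the silyl ether are inert.

Step 14
Reactants: 20 (the 12,18-diol from step 13)
Product: 21 (4R,5R,6S,9S,10R)-6-[(tert-butyldimethylsilyl)oxy]-12-iodo-13,14,15,16-tetranorlabd-8(17)-en-18-ol
Conditions: PPh3, I2, imidazole, CH2Cl2, 0 °C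
Reagents that add atoms: iodine, [I][I]
Why: In this Appel reaction the unhindered C12 alcohol is converted into the iodide by SN2 displacement of its alkoxyphosphonium salt, whereas the neopentyl C18 alcohol cannot be displaced and should be recovered on work-up.

Step 15
Reactants: 21 (the 12-iodo-18-ol from step 14)
Product: 22 (4R,5R,6S,9S,10R)-6-[(tert-butyldimethylsilyl)oxy]-12-iodo-13,14,15,16-tetranorlabd-8(17)-en-18-yl benzoate
Conditions: BzCl, pyridine, DMAP (cat.), CH2Cl2, 0 °C → rt
Reagents that add atoms: benzoyl chloride, O=C(Cl)c1ccccc1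
Why: Nucleophile-catalysed acylation of the only free hydroxyl group should install the C18 benzoate with no competition from O-6, which is still silylated.

Step 16
Reactants: 23 but-2-ynoic acid
Product: 24 (2Z)-3-iodobut-2-enoic acid
Conditions: NaI, AcOH, 115 °C
Reagents that add atoms: sodium iodide, [Na+].[I-]
Why: Anti hydroiodination of the ynoic acid (iodide to the β-carbon, proton to the α-carbon from the opposite side) should give the (Z)-β-iodo acid.

Step 17
Reactants: 24 (2Z)-3-iodobut-2-enoic acid
Product: 25 2-(trimethylsilyl)ethyl (2Z)-3-iodobut-2-enoate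
Conditions: Me3SiCH2CH2OH, DCC, DMAP (cat.), CH2Cl2, 0 °C → rt
Reagents that add atoms: 2-(trimethylsilyl)ethanol, C[Si](C)(C)CCO
Why: Steglich esterification under near-neutral conditions keeps the (Z)-geometry and masks the acid as an ester that fluoride can remove in the presence of the benzoate.

Step 18
Reactants: 22 (the 12-iodo 18-benzoate from step 15); 25 2-(trimethylsilyl)ethyl (2Z)-3-iodobut-2-enoate
Product: 27 2-(trimethylsilyl)ethyl (4R,5R,6S,9S,10R,13Z)-18-(benzoyloxy)-6-[(tert-butyldimethylsilyl)oxy]labda-8(17),13-dien-15-oate, via alkylzinc iodide 26 (not isolated)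
Conditions: Zn dust (activated with TMSCl and BrCH2CH2Br), DMA, 40 °C; then 25, Pd(PPh3)4 (5 mol%), THF, rt
Reagents that add atoms: none
Why: In this Negishi coupling zinc inserts into the primary C–I bond (benzoate, silyl ether and alkene are tolerated) and the alkylzinc iodide couples with the alkenyl iodide under palladium catalysis with retention of the (Z)-geometry, forming C12–C13.

Step 19
Reactants: 27 (the coupled ester from step 18)
Product: 28 (4R,5R,6S,9S,10R,13Z)-18-(benzoyloxy)-6-[(tert-butyldimethylsilyl)oxy]labda-8(17),13-dien-15-oic acid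
Conditions: TBAF (1.5 equiv), THF, 0 °C → rt; dilute aq. HCl work-up
Reagents that add atoms: none
Why: Fluoride attacks the trimethylsilyl group and the ester fragments by β-elimination into ethylene and the carboxylate, which should free the C15 acid without saponification; O-6 is still silylated, so no alkoxide is present to move the benzoate.

Step 20
Reactants: 28 (the 6-O-silyl acid from step 19)
Product: 29 (4R,5R,6S,9S,10R,13Z)-18-(benzoyloxy)-6-hydroxylabda-8(17),13-dien-15-oic acid
Conditions: HF·pyridine, pyridine, THF, 0 °C → rt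
Reagents that add atoms: none
Why: Buffered HF·pyridine should cleave the remaining silyl ether at O-6 (acid-type desilylation); the benzoate, the acid and both alkenes are stable to these mildly acidic conditions.

Compound list
1 | diethyl oxalate | CCOC(=O)C(=O)OCC | starting material
2 | ethyl 2-oxopent-4-enoate | C=CCC(=O)C(=O)OCC | intermediate
3 | ethyl 2-(prop-2-en-1-yl)-1,3-dioxolane-2-carboxylate | C=CCC1(OCCO1)C(=O)OCC | intermediate
4 | 2-(prop-2-en-1-yl)-1,3-dioxolane-2-carbaldehyde (not isolated) | C=CCC1(OCCO1)C=O | intermediate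
5 | methyl (2E)-3-[2-(prop-2-en-1-yl)-1,3-dioxolan-2-yl]prop-2-enoate | C=CCC1(OCCO1)/C=C/C(=O)OC | intermediate
6 | secondary ozonide of 5 at the terminal alkene, methyl (2E)-3-{2-[(1,2,4-trioxolan-3-yl)methyl]-1,3-dioxolan-2-yl}prop-2-enoate (not isolated) | COC(=O)/C=C/C1(CC2OCOO2)OCCO1 | intermediate
7 | methyl (2E)-3-[2-(2-oxoethyl)-1,3-dioxolan-2-yl]prop-2-enoate | O=CCC1(OCCO1)/C=C/C(=O)OC | intermediate
8 | 3-methylcyclohex-2-en-1-one | CC1=CC(=O)CCC1 | starting material
9 | (chloromethyl)dimethyl(phenyl)silane | ClC[Si](C)(C)c1ccccc1 | starting material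
10 | {[dimethyl(phenyl)silyl]methyl}magnesium chloride (not isolated) | Cl[Mg]C[Si](C)(C)c1ccccc1 | intermediate
11 | chloromagnesium (3R)-3-{[dimethyl(phenyl)silyl]methyl}-3-methylcyclohex-1-en-1-olate (not isolated) | Cl[Mg]OC1=C[C@](C)(C[Si](C)(C)c2ccccc2)CCC1 | intermediate
12 | (3R)-3-{[dimethyl(phenyl)silyl]methyl}-3-methylcyclohex-1-en-1-yl trifluoromethanesulfonate | O=S(=O)(OC1=C[C@](C)(C[Si](C)(C)c2ccccc2)CCC1)C(F)(F)F | intermediate
13 | dimethyl{[(1R)-1-methyl-3-[(trimethylsilyl)methyl]cyclohex-2-en-1-yl]methyl}(phenyl)silane | C[Si](C)(C)CC1=C[C@](C)(C[Si](C)(C)c2ccccc2)CCC1 | intermediate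
14 | methyl (2E)-3-{2-[(2S)-2-[(1R,2R)-2-{[dimethyl(phenyl)silyl]methyl}-2-methyl-6-methylidenecyclohexyl]-2-hydroxyethyl]-1,3-dioxolan-2-yl}prop-2-enoate (labdane positions 4R,5R,6S) | C=C1CCC[C@@](C)(C[Si](C)(C)c2ccccc2)[C@@H]1[C@@H](O)CC1(OCCO1)/C=C/C(=O)OC | intermediate
15 | methyl (2E)-3-{2-[(2S)-2-[(tert-butyldimethylsilyl)oxy]-2-[(1R,2R)-2-{[dimethyl(phenyl)silyl]methyl}-2-methyl-6-methylidenecyclohexyl]ethyl]-1,3-dioxolan-2-yl}prop-2-enoate (key-step precursor) | C=C1CCC[C@@](C)(C[Si](C)(C)c2ccccc2)[C@@H]1[C@@H](O[Si](C)(C)C(C)(C)C)CC1(OCCO1)/C=C/C(=O)OC | intermediate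
16 | methyl (4R,5R,6S,9R,10S)-6-[(tert-butyldimethylsilyl)oxy]-18-[dimethyl(phenyl)silyl]-8,8-(ethylenedioxy)-13,14,15,16,17-pentanorlabdan-12-oate (trans-decalin; 5α-H, 9α-H, 10β-CH3; key-step product) | C12(OCCO1)C[C@H](O[Si](C)(C)C(C)(C)C)[C@H]3[C@](C)(C[Si](C)(C)c4ccccc4)CCC[C@]3(C)[C@H]2CC(=O)OC | intermediate
17 | methyl (4R,5R,6S,9R,10S)-6-[(tert-butyldimethylsilyl)oxy]-8,8-(ethylenedioxy)-18-hydroxy-13,14,15,16,17-pentanorlabdan-12-oate | C12(OCCO1)C[C@H](O[Si](C)(C)C(C)(C)C)[C@H]3[C@](C)(CO)CCC[C@]3(C)[C@H]2CC(=O)OC | intermediate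
18 | methyl (4R,5R,6S,9R,10S)-6-[(tert-butyldimethylsilyl)oxy]-18-hydroxy-8-oxo-13,14,15,16,17-pentanorlabdan-12-oate | O=C1C[C@H](O[Si](C)(C)C(C)(C)C)[C@H]2[C@](C)(CO)CCC[C@]2(C)[C@H]1CC(=O)OC | intermediate
19 | methyl (4R,5R,6S,9S,10R)-6-[(tert-butyldimethylsilyl)oxy]-18-hydroxy-13,14,15,16-tetranorlabd-8(17)-en-12-oate | C=C1C[C@H](O[Si](C)(C)C(C)(C)C)[C@H]2[C@](C)(CO)CCC[C@]2(C)[C@H]1CC(=O)OC | intermediate
20 | (4R,5R,6S,9S,10R)-6-[(tert-butyldimethylsilyl)oxy]-13,14,15,16-tetranorlabd-8(17)-ene-12,18-diol | C=C1C[C@H](O[Si](C)(C)C(C)(C)C)[C@H]2[C@](C)(CO)CCC[C@]2(C)[C@H]1CCO | intermediate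
21 | (4R,5R,6S,9S,10R)-6-[(tert-butyldimethylsilyl)oxy]-12-iodo-13,14,15,16-tetranorlabd-8(17)-en-18-ol | C=C1C[C@H](O[Si](C)(C)C(C)(C)C)[C@H]2[C@](C)(CO)CCC[C@]2(C)[C@H]1CCI | intermediate
22 | (4R,5R,6S,9S,10R)-6-[(tert-butyldimethylsilyl)oxy]-12-iodo-13,14,15,16-tetranorlabd-8(17)-en-18-yl benzoate | C=C1C[C@H](O[Si](C)(C)C(C)(C)C)[C@H]2[C@](C)(COC(=O)c3ccccc3)CCC[C@]2(C)[C@H]1CCI | intermediate
23 | but-2-ynoic acid | CC#CC(=O)O | starting material
24 | (2Z)-3-iodobut-2-enoic acid | C/C(I)=C/C(=O)O | intermediate
25 | 2-(trimethylsilyl)ethyl (2Z)-3-iodobut-2-enoate | C/C(I)=C/C(=O)OCC[Si](C)(C)C | intermediate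
26 | 12-(iodozincio) derivative of 22, the alkylzinc iodide (not isolated) | C=C1C[C@H](O[Si](C)(C)C(C)(C)C)[C@H]2[C@](C)(COC(=O)c3ccccc3)CCC[C@]2(C)[C@H]1CC[Zn]I | intermediate
27 | 2-(trimethylsilyl)ethyl (4R,5R,6S,9S,10R,13Z)-18-(benzoyloxy)-6-[(tert-butyldimethylsilyl)oxy]labda-8(17),13-dien-15-oate | C=C1C[C@H](O[Si](C)(C)C(C)(C)C)[C@H]2[C@](C)(COC(=O)c3ccccc3)CCC[C@]2(C)[C@H]1CC/C(C)=C\C(=O)OCC[Si](C)(C)C | intermediate
28 | (4R,5R,6S,9S,10R,13Z)-18-(benzoyloxy)-6-[(tert-butyldimethylsilyl)oxy]labda-8(17),13-dien-15-oic acid | C=C1C[C@H](O[Si](C)(C)C(C)(C)C)[C@H]2[C@](C)(COC(=O)c3ccccc3)CCC[C@]2(C)[C@H]1CC/C(C)=C\C(=O)O | intermediate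
29 | (4R,5R,6S,9S,10R,13Z)-18-(benzoyloxy)-6-hydroxylabda-8(17),13-dien-15-oic acid (CNP0304840.1) | C=C1C[C@H](O)[C@H]2[C@](C)(COC(=O)c3ccccc3)CCC[C@]2(C)[C@H]1CC/C(C)=C\C(=O)O | target

Total step count: 20.
Longest linear sequence: 16 steps (from 1 through steps 1–4, 7–15 and 18–20); the branch from 8 is 14 steps.

Steps most likely to fail

Step 9 (ring closure). The tertiary C10 radical may be quenched by a second hydrogen-atom transfer (net hydrogenation of the methylene), or the iron hydride may reduce the enoate, before the radical reaches the hindered C9. The fallback generates the same radical without any metal hydride. Setting out from 15, the methylene would be epoxidised (mCPBA, NaHCO3, CH2Cl2, 0 °C; the enoate is too electron-poor to react) to the spiro-epoxide F1. Cp2TiCl (from Cp2TiCl2 and Zn dust, THF, rt; trivalent titanium) should open it homolytically to the tertiary C10 radical, now carrying CH2O–Ti at C20, which closes ring B on C9 and gives the 20-hydroxy ketal ester F2. The primary alcohol would be converted into the imidazole-1-carbothioate F3 (1,1′-thiocarbonyldiimidazole, DMAP, toluene, 80 °C) and reduced (Bu3SnH, AIBN, toluene, 110 °C; Barton–McCombie deoxygenation), which returns to 16.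

Step 7 (C5–C6 bond). Stereocontrol may erode during the C–C bond formation: a synclinal instead of an antiperiplanar approach of the aldehyde would deliver the C6 epimer. Attack on the silylmethyl face of C5 would be a second leak, one that cannot be recycled. The fallback sets C6 by hydride delivery instead. Setting out from 14 (as its mixture of C6 epimers), oxidation (Dess–Martin periodinane, NaHCO3, CH2Cl2, 0 °C) would give the β,γ-unsaturated ketone F4, used at once because H-5 is both allylic and α to the carbonyl. Corey–Bakshi–Shibata reduction then follows, with the oxazaborolidine enantiomer that gives the (6S)-alcohol (expected to be (R)-2-methyl-CBS) and catecholborane in toluene at −78 °C. This agrees with the Felkin–Anh preference for hydride attack anti to C4, and returns to 14.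

Step 5 (quaternary C4). Transfer of the α-silylmethyl group from copper may be slow, since it is a reluctant ligand in cuprate chemistry, and this would bring low conversion or poor enantiofacial discrimination. The fallback exchanges the roles of the two C4 substituents. Setting out from the Grignard reagent 10, addition to 3-ethoxycyclohex-2-en-1-one and dilute aqueous acid at 0 °C (Stork–Danheiser transposition) would give the enone F5. Copper-catalysed asymmetric conjugate addition of AlMe3 follows (copper thiophene-2-carboxylate Cu(O2CC4H3S), monovalent copper, with a chiral phosphoramidite chosen for the R centre; Et2O, −30 °C). Trapping the aluminium enolate with Ac2O would give the enol acetate F6. MeLi (2 equiv, THF, 0 °C) then regenerates the regiodefined enolate, and PhNTf2 returns to 12.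

Further compounds
F1 | step 9 | 10,20-epoxide of 15 (spiro-oxirane at C10, either epimer) | C1OC12CCC[C@@](C)(C[Si](C)(C)c3ccccc3)[C@@H]2[C@@H](O[Si](C)(C)C(C)(C)C)CC4(OCCO4)/C=C/C(=O)OC
F2 | step 9 | 20-hydroxy analogue of 16 (10β-CH2OH) | C12(OCCO1)C[C@H](O[Si](C)(C)C(C)(C)C)[C@H]3[C@](C)(C[Si](C)(C)c4ccccc4)CCC[C@]3(CO)[C@H]2CC(=O)OC
F3 | step 9 | O-20 (1H-imidazol-1-yl)carbothioate of F2 | C12(OCCO1)C[C@H](O[Si](C)(C)C(C)(C)C)[C@H]3[C@](C)(C[Si](C)(C)c4ccccc4)CCC[C@]3(COC(=S)n5ccnc5)[C@H]2CC(=O)OC
F4 | step 7 | 6-oxo compound corresponding to 14 | C=C1CCC[C@@](C)(C[Si](C)(C)c2ccccc2)[C@@H]1C(=O)CC1(OCCO1)/C=C/C(=O)OC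
F5 | step 5 | 3-{[dimethyl(phenyl)silyl]methyl}cyclohex-2-en-1-one | O=C1C=C(C[Si](C)(C)c2ccccc2)CCC1
F6 | step 5 | (3R)-3-{[dimethyl(phenyl)silyl]methyl}-3-methylcyclohex-1-en-1-yl acetate | CC(=O)OC1=C[C@](C)(C[Si](C)(C)c2ccccc2)CCC1
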